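Everything rests on cutting the C4a–C5 bond of the carbocycle (ring B). In lepadin H the hydrogens at C4a and C5 are cis and sit beside the nitrogen-bearing C8a. This is the imprint of a thermal disrotatory 6π closure of the triene C4a=C8a–C8=C7–C6=C5 with E,Z,E geometry. One heating step thus forms ring B, the C4a–C5 bond and both stereocentres, and leaves a dienecarbamate for setting C8a by hydrogenation. The precursor is an L-alanine-derived N-Boc 2-methyl-3-silyloxy-1,2,3,4-tetrahydropyridine (ring A). Its enecarbamate alkene is the first triene unit, and its C8a carries a (1Z,3E)-dienyl chain with the protected C5′ carbinol.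

Key step: step 13

Remarks on the chemistry
- Numbering: decahydroquinoline numbering (N1, C2, C3, C4, C4a, C5–C8, C8a; side chain C1′–C8′) is used for all intermediates, including monocyclic ones. Ring A is the piperidine and ring B the carbocycle.
- Assumption: the SMILES is read as (2S,3R,4aS,5S,8aR,5′R). H2, H4a, H5, H8a and the C3 oxygen lie on one face; the C2 methyl and the C5 chain lie on the other. An L-alanine building block (2S) and the (R)-epoxide (5′R) are consistent with this reading.
- Design of the precursor: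
  - The C3 OTBS group, which is the facial control element, is the only silyl group, so its later removal needs no selectivity.
  - The C5′ oxygen is carried as a tert-butyl ether, which leaves together with Boc in one final acid step.
  - The lactam is activated as its enol phosphate, which is easier to handle than an N-Boc enol triflate.
  - The central Z-alkene is made with activated zinc, which stops at the alkene.

Step 1
Reactants: 1 N-Boc-L-alanine N-methoxy-N-methylamide; 2 but-3-en-1-ylmagnesium bromide (2.5 equiv, THF solution)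
Product: 3 tert-butyl (S)-(3-oxohept-6-en-2-yl)carbamate
Conditions: THF, 0 °C → rt; aq. NH4Cl
Reagents that add atoms: none
Why: Weinreb ketone synthesis, in which the first equivalent of Grignard reagent deprotonates the carbamate N–H (this also guards C2 against enolisation) and the second adds only once because the chelated tetrahedral adduct survives until the quench.

Step 2
Reactants: 3 tert-butyl (S)-(3-oxohept-6-en-2-yl)carbamate
Product: 4 tert-butyl [(2S,3R)-3-hydroxyhept-6-en-2-yl]carbamate
Conditions: LiAlH(Ot-Bu)3, EtOH, −78 °C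
Reagents that add atoms: none
Why: Chelation-controlled (Cram-chelate) hydride reduction of an N-Boc α-amino ketone, in which the metal ties carbamate and ketone together and hydride enters past the C2–H, so the anti (2S,3R) amino alcohol should dominate and any syn isomer can be removed by chromatography.

Step 3
Reactants: 4 tert-butyl [(2S,3R)-3-hydroxyhept-6-en-2-yl]carbamate
Product: 5 tert-butyl [(2S,3R)-3-(tert-butyldimethylsilyloxy)hept-6-en-2-yl]carbamate
Conditions: TBSCl, imidazole, DMF, rt
Reagents that add atoms: tert-butyldimethylsilyl chloride, CC(C)(C)[Si](C)(C)Cl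
Why: Imidazole-promoted silylation of a secondary alcohol, in which the carbamate N–H does not compete, blocks lactol formation in the next step and installs the later facial control element.

Step 4
Reactants: 5 tert-butyl [(2S,3R)-3-(tert-butyldimethylsilyloxy)hept-6-en-2-yl]carbamate
Product: 8 tert-butyl (2S,3R)-3-(tert-butyldimethylsilyloxy)-6-hydroxy-2-methylpiperidine-1-carboxylate (lactamol; both epimers at the carbinol carbon), via secondary ozonide 6 (not isolated), via open-chain aldehyde 7 (not isolated)
Conditions: O3, CH2Cl2, −78 °C; then Me2S, −78 °C → rt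
Reagents that add atoms: ozone, [O-][O+]=O
Why: Ozonolysis with reductive work-up cleaves the only alkene, and the δ-carbamoyl aldehyde closes spontaneously to the six-membered N-Boc hemiaminal, whose new centre is irrelevant because it is oxidised next.

Step 5
Reactants: 8 lactamol
Product: 9 tert-butyl (2S,3R)-3-(tert-butyldimethylsilyloxy)-2-methyl-6-oxopiperidine-1-carboxylate (N-Boc lactam; the carbonyl carbon is C8a)
Conditions: (n-Pr)4N[RuO4] (5 mol %), NMO, 4 Å MS, CH2Cl2, rt
Reagents that add atoms: none
Why: Ley–Griffith oxidation of a cyclic N-acyl hemiaminal to the N-Boc lactam under neutral, anhydrous conditions that leave TBS and Boc untouched.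

Step 6
Reactants: 9 N-Boc lactam
Product: 11 tert-butyl (2S,3R)-3-(tert-butyldimethylsilyloxy)-6-(diphenoxyphosphoryloxy)-2-methyl-3,4-dihydropyridine-1(2H)-carboxylate (enol phosphate), via potassium enolate 10 (not isolated)
Conditions: KN(SiMe3)2, THF, −78 °C; then (PhO)2P(O)Cl, −78 °C; chromatography on Et3N-deactivated silica
Reagents that add atoms: diphenyl chlorophosphate, O=P(Cl)(Oc1ccccc1)Oc1ccccc1
Why: Kinetic enolisation of the N-Boc lactam at C4a followed by O-phosphorylation gives the ketene aminal phosphate as a stable cross-coupling partner, and E1cB loss cannot occur because the silyloxy group sits on the γ-carbon (C3).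

Step 7
Reactants: 12 5-bromopent-1-ene; 13 (R)-2-propyloxirane
Product: 15 (R)-dec-9-en-4-ol, via pent-4-enylmagnesium bromide 14 (not isolated)
Conditions: Mg, THF, rt → 40 °C; then CuI (10 mol %), 13, −30 → 0 °C; aq. NH4Cl
Reagents that add atoms: none
Why: Copper-catalysed Grignard opening of a terminal epoxide by SN2 attack at the unsubstituted carbon leaves the C–O stereocentre untouched, so it becomes C5′ (R).

Step 8
Reactants: 15 (R)-dec-9-en-4-ol
Product: 16 (R)-7-tert-butoxydec-1-ene
Conditions: Cl3CC(=NH)Ot-Bu, BF3·OEt2 (cat.), cyclohexane/CH2Cl2, rt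
Reagents that add atoms: tert-butyl 2,2,2-trichloroacetimidate, CC(C)(C)OC(=N)C(Cl)(Cl)Cl
Why: Acid-catalysed tert-butylation of an alcohol with the trichloroacetimidate gives an ether that resists base, fluoride, palladium, heat and hydrogen and later leaves in the same acid step as Boc.

Step 9
Reactants: 16 (R)-7-tert-butoxydec-1-ene; 17 (E)-but-2-enal (5 equiv)
Product: 18 (R,E)-8-tert-butoxyundec-2-enal
Conditions: second-generation Hoveyda–Grubbs catalyst RuCl2(SIMes)(=CH-C6H4-2-Oi-Pr) (3 mol %), CH2Cl2, 40 °C
Reagents that add atoms: none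
Why: Olefin cross-metathesis of a terminal alkene with an electron-poor enal favours the cross product and the thermodynamic E-alkene, which fixes the C5=C6 geometry.

Step 10
Reactants: 18 (R,E)-8-tert-butoxyundec-2-enal
Product: 19 (R,E)-9-tert-butoxydodec-3-en-1-yne
Conditions: Me3SiCHN2, LiN(i-Pr)2, THF, −78 °C → rt; aq. NH4Cl
Reagents that add atoms: (trimethylsilyl)diazomethane, C[Si](C)(C)C=[N+]=[N-]
Why: Colvin rearrangement, in which 1,2-addition of the lithiated diazo compound, Peterson-type loss of silanolate, loss of N2 and a 1,2-hydrogen shift of the alkylidene carbene give the terminal enyne without touching the E-alkene and without the methanol conjugate addition that troubles enals under Ohira–Bestmann conditions.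

Step 11
Reactants: 11 enol phosphate; 19 (R,E)-9-tert-butoxydodec-3-en-1-yne
Product: 20 tert-butyl (2S,3R)-6-[(3E,9R)-9-tert-butoxydodec-3-en-1-yn-1-yl]-3-(tert-butyldimethylsilyloxy)-2-methyl-3,4-dihydropyridine-1(2H)-carboxylate (dienyne)
Conditions: PdCl2(PPh3)2 (5 mol %), CuI (10 mol %), Et3N/CHCl3 (2:1, degassed), 55 °C
Reagents that add atoms: none
Why: Sonogashira coupling of a lactam-derived enol phosphate with a terminal alkyne, a known reaction of N-Boc ketene aminal phosphates, forms C8a–C8 under mildly basic conditions that every protecting group tolerates.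

Step 12
Reactants: 20 dienyne
Product: 21 tert-butyl (2S,3R)-6-[(1Z,3E,9R)-9-tert-butoxydodeca-1,3-dien-1-yl]-3-(tert-butyldimethylsilyloxy)-2-methyl-3,4-dihydropyridine-1(2H)-carboxylate (amidotriene)
Conditions: Zn dust activated with Cu(OAc)2 and AgNO3, MeOH/H2O/THF, 35 °C, dark; filtration, no acid
Reagents that add atoms: none
Why: cis-Semireduction of a conjugated alkyne with activated zinc in protic medium acts only on triple bonds flanked by π systems, stops at the alkene and delivers both hydrogens syn, so C7=C8 should be Z while the two neighbouring alkenes stay intact.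

Step 13
Reactants: 21 amidotriene
Product: 22 tert-butyl (2S,3R,4aS,5S)-5-[(R)-5-tert-butoxyoctyl]-3-(tert-butyldimethylsilyloxy)-2-methyl-3,4,4a,5-tetrahydroquinoline-1(2H)-carboxylate (dienecarbamate with C8a=C8 and C6=C7; H4a and H5 cis)
Conditions: toluene (0.01 M, degassed), BHT (cat.), 120 °C, sealed base-washed tube
Reagents that add atoms: none
Why: The six π electrons of C4a=C8a–C8=C7–C6=C5 reorganise in a concerted, thermally allowed disrotatory 6π-electrocyclisation that creates the C4a–C5 σ bond and moves the π bonds to C8a=C8 and C6=C7, the closest known reaction type being the thermal ring closure of amido-substituted (E,Z,E)-hexatrienes to cyclohexadienes. Ring B (C4a–C5–C6–C7–C8–C8a) closes in this pericyclic six-atom mode, both termini becoming sp3 in the same event. The relative configuration at C4a and C5 follows from orbital symmetry: C4 on C4a and C1′ on C5 both point outward in the triene (ring A fixes the first geometry, step 12 the central Z-alkene, step 9 the E-alkene), so they turn to the same side and H4a and H5 end cis. The absolute sense (4aS,5S) requires torquoselectivity, which the half-chair of ring A should supply: A(1,3) strain with the Boc group holds the C2 methyl axial, the trans C3 OTBS group is then axial on the other face and 1,3 to C4a, and it shields that lobe of C4a so that C5 bonds on the methyl-side face. Rotation in the opposite sense would in addition force ring A into a boat or push the methyl group equatorial against the carbamate. The Boc group also disfavours the s-trans rotamer about C8a–C8, no inward alkyl group is available for a 1,7-hydrogen shift, and the moderate temperature keeps 1,5-hydrogen shifts of the product and Boc thermolysis slow.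

Step 14
Reactants: 22 dienecarbamate
Product: 23 tert-butyl (2S,3R,4aS,5S,8aR)-5-[(R)-5-tert-butoxyoctyl]-3-(tert-butyldimethylsilyloxy)-2-methyloctahydroquinoline-1(2H)-carboxylate (cis-fused)
Conditions: H2 (1–4 bar), Pd/C (10 wt %), EtOAc, rt
Reagents that add atoms: none
Why: Heterogeneous catalytic hydrogenation (syn addition) saturates C6=C7 and the enecarbamate, and because the face of C8a bearing the axial C2 methyl (1,3 to C8a) and the pseudo-axial C5 chain is shielded, hydrogen should arrive on the face of H4a and H5 to give the cis-fused (8aR) system with the 2,8a-cis relationship usual for reduction of N-acyl 2-alkyl tetrahydropyridines.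

Step 15
Reactants: 23 silyl ether
Product: 24 tert-butyl (2S,3R,4aS,5S,8aR)-5-[(R)-5-tert-butoxyoctyl]-3-hydroxy-2-methyloctahydroquinoline-1(2H)-carboxylate
Conditions: n-Bu4NF (3 equiv), THF, rt → 45 °C
Reagents that add atoms: none
Why: Fluoride desilylation needs no selectivity here because the TBS ether is the only silicon group, and Boc and the tert-butyl ether are inert to fluoride.

Step 16
Reactants: 24 C3 alcohol; 25 (2E,4E)-octa-2,4-dienoic acid
Product: 27 tert-butyl (2S,3R,4aS,5S,8aR)-5-[(R)-5-tert-butoxyoctyl]-2-methyl-3-[(2E,4E)-octa-2,4-dienoyloxy]octahydroquinoline-1(2H)-carboxylate, via mixed anhydride 26 (not isolated)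
Conditions: 25, 2,4,6-Cl3C6H2COCl, Et3N, toluene, rt; then 24, DMAP, toluene, rt → 40 °C
Reagents that add atoms: none
Why: Yamaguchi esterification, in which DMAP opens the mixed anhydride at the dienoyl carbonyl and the acylpyridinium acylates the hindered axial C3 hydroxyl with retention at C3 and without moving the E,E-diene.

Step 17
Reactants: 27 protected ester
Product: 28 lepadin H, (2S,3R,4aS,5S,8aR)-5-[(R)-5-hydroxyoctyl]-2-methyldecahydroquinolin-3-yl (2E,4E)-octa-2,4-dienoate
Conditions: TFA/CH2Cl2 (1:1), 0 °C → rt; then sat. aq. NaHCO3 (brief)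
Reagents that add atoms: none
Why: Acidolysis by loss of tert-butyl cation removes the Boc group and the tert-butyl ether in one operation, the protonated amine cannot attack the ester, and the short bicarbonate work-up frees the base and cleaves any C5′ trifluoroacetate.

Compound list
1 | tert-butyl (S)-[1-(methoxy(methyl)amino)-1-oxopropan-2-yl]carbamate (N-Boc-L-alanine Weinreb amide) | C[C@H](NC(=O)OC(C)(C)C)C(=O)N(C)OC | starting material
2 | but-3-en-1-ylmagnesium bromide | C=CCC[Mg]Br | starting material
3 | tert-butyl (S)-(3-oxohept-6-en-2-yl)carbamate | C[C@H](NC(=O)OC(C)(C)C)C(=O)CCC=C | intermediate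
4 | tert-butyl [(2S,3R)-3-hydroxyhept-6-en-2-yl]carbamate | C[C@H](NC(=O)OC(C)(C)C)[C@H](O)CCC=C | intermediate
5 | tert-butyl [(2S,3R)-3-(tert-butyldimethylsilyloxy)hept-6-en-2-yl]carbamate | C[C@H](NC(=O)OC(C)(C)C)[C@H](O[Si](C)(C)C(C)(C)C)CCC=C | intermediate
6 | secondary ozonide (1,2,4-trioxolane) of 5 | C[C@H](NC(=O)OC(C)(C)C)[C@H](O[Si](C)(C)C(C)(C)C)CCC1OCOO1 | intermediate
7 | tert-butyl [(2S,3R)-3-(tert-butyldimethylsilyloxy)-6-oxohexan-2-yl]carbamate | C[C@H](NC(=O)OC(C)(C)C)[C@H](O[Si](C)(C)C(C)(C)C)CCC=O | intermediate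
8 | tert-butyl (2S,3R)-3-(tert-butyldimethylsilyloxy)-6-hydroxy-2-methylpiperidine-1-carboxylate | C[C@@H]1N(C(=O)OC(C)(C)C)C(O)CC[C@H]1O[Si](C)(C)C(C)(C)C | intermediate
9 | tert-butyl (2S,3R)-3-(tert-butyldimethylsilyloxy)-2-methyl-6-oxopiperidine-1-carboxylate | C[C@@H]1N(C(=O)OC(C)(C)C)C(=O)CC[C@H]1O[Si](C)(C)C(C)(C)C | intermediate
10 | potassium enolate of 9 | C[C@@H]1N(C(=O)OC(C)(C)C)C([O-])=CC[C@H]1O[Si](C)(C)C(C)(C)C.[K+] | intermediate
11 | tert-butyl (2S,3R)-3-(tert-butyldimethylsilyloxy)-6-(diphenoxyphosphoryloxy)-2-methyl-3,4-dihydropyridine-1(2H)-carboxylate | C[C@@H]1N(C(=O)OC(C)(C)C)C(OP(=O)(Oc2ccccc2)Oc2ccccc2)=CC[C@H]1O[Si](C)(C)C(C)(C)C | intermediate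
12 | 5-bromopent-1-ene | C=CCCCBr | starting material
13 | (R)-2-propyloxirane | CCC[C@@H]1CO1 | starting material
14 | pent-4-en-1-ylmagnesium bromide | C=CCCC[Mg]Br | intermediate
15 | (R)-dec-9-en-4-ol | CCC[C@@H](O)CCCCC=C | intermediate
16 | (R)-7-tert-butoxydec-1-ene | CCC[C@@H](OC(C)(C)C)CCCCC=C | intermediate
17 | (E)-but-2-enal | C/C=C/C=O | starting material
18 | (R,E)-8-tert-butoxyundec-2-enal | CCC[C@@H](OC(C)(C)C)CCCC/C=C/C=O | intermediate
19 | (R,E)-9-tert-butoxydodec-3-en-1-yne | CCC[C@@H](OC(C)(C)C)CCCC/C=C/C#C | intermediate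
20 | tert-butyl (2S,3R)-6-[(3E,9R)-9-tert-butoxydodec-3-en-1-yn-1-yl]-3-(tert-butyldimethylsilyloxy)-2-methyl-3,4-dihydropyridine-1(2H)-carboxylate | C[C@@H]1N(C(=O)OC(C)(C)C)C(C#C/C=C/CCCC[C@H](OC(C)(C)C)CCC)=CC[C@H]1O[Si](C)(C)C(C)(C)C | intermediate
21 | tert-butyl (2S,3R)-6-[(1Z,3E,9R)-9-tert-butoxydodeca-1,3-dien-1-yl]-3-(tert-butyldimethylsilyloxy)-2-methyl-3,4-dihydropyridine-1(2H)-carboxylate | C[C@@H]1N(C(=O)OC(C)(C)C)C(/C=C\C=C\CCCC[C@H](OC(C)(C)C)CCC)=CC[C@H]1O[Si](C)(C)C(C)(C)C | intermediate
22 | tert-butyl (2S,3R,4aS,5S)-5-[(R)-5-tert-butoxyoctyl]-3-(tert-butyldimethylsilyloxy)-2-methyl-3,4,4a,5-tetrahydroquinoline-1(2H)-carboxylate | CC(C)(C)[Si](C)(C)O[C@@H]1C[C@H]2[C@@H](CCCC[C@H](OC(C)(C)C)CCC)C=CC=C2N(C(=O)OC(C)(C)C)[C@H]1C | intermediate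
23 | tert-butyl (2S,3R,4aS,5S,8aR)-5-[(R)-5-tert-butoxyoctyl]-3-(tert-butyldimethylsilyloxy)-2-methyloctahydroquinoline-1(2H)-carboxylate | CC(C)(C)[Si](C)(C)O[C@@H]1C[C@H]2[C@@H](CCCC[C@H](OC(C)(C)C)CCC)CCC[C@H]2N(C(=O)OC(C)(C)C)[C@H]1C | intermediate
24 | tert-butyl (2S,3R,4aS,5S,8aR)-5-[(R)-5-tert-butoxyoctyl]-3-hydroxy-2-methyloctahydroquinoline-1(2H)-carboxylate | O[C@@H]1C[C@H]2[C@@H](CCCC[C@H](OC(C)(C)C)CCC)CCC[C@H]2N(C(=O)OC(C)(C)C)[C@H]1C | intermediate
25 | (2E,4E)-octa-2,4-dienoic acid | CCC/C=C/C=C/C(=O)O | starting material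
26 | (2E,4E)-octa-2,4-dienoic 2,4,6-trichlorobenzoic anhydride | CCC/C=C/C=C/C(=O)OC(=O)c1c(Cl)cc(Cl)cc1Cl | intermediate
27 | tert-butyl (2S,3R,4aS,5S,8aR)-5-[(R)-5-tert-butoxyoctyl]-2-methyl-3-[(2E,4E)-octa-2,4-dienoyloxy]octahydroquinoline-1(2H)-carboxylate | CCC/C=C/C=C/C(=O)O[C@@H]1C[C@H]2[C@@H](CCCC[C@H](OC(C)(C)C)CCC)CCC[C@H]2N(C(=O)OC(C)(C)C)[C@H]1C | intermediate
28 | lepadin H | CCC/C=C/C=C/C(=O)O[C@@H]1C[C@H]2[C@@H](CCCC[C@H](O)CCC)CCC[C@H]2N[C@H]1C | target

Total step count: 17 steps.
Longest linear sequence: 13 steps (steps 1–6 and 11–17, from 1 to 28). The chain branch (steps 7–10) joins at step 11.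

Steps most likely to fail

1. Step 13.
- Risk: C5 may bond to both faces of C4a (weak torquoselectivity). The closure may also need a temperature at which 1,5-hydrogen shifts in the cyclohexadiene and thermal loss of Boc begin to compete.
- Fallback: the control element in the substrate is strengthened, not the conditions.
  - Setting out from dienyne 20, n-Bu4NF in THF would free the C3 alcohol F1.
  - TIPSOTf and 2,6-lutidine (CH2Cl2, −40 → 0 °C) would give the triisopropylsilyl ether F2. Its three branched arms reach much closer to C4a than the methyl groups of TBS.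
  - Zinc semireduction as in step 12 would give the amidotriene F3.
  - Heating as in step 13 would give the hexahydroquinoline F4.
  - Hydrogenation as in step 14 would give the decahydroquinoline F5.
  - n-Bu4NF then comes back to the route at alcohol 24.

2. Step 12.
- Risk: over-reduction of the conjugated system, stalled conversion of the lipophilic dienyne in the aqueous medium, or drift of the new alkene from Z to E.
- Fallback: the Z-alkene is made by olefination and no alkyne is passed through.
  - Setting out from enal 18, a Stork–Zhao olefination (Ph3P+CH2I I−, NaN(SiMe3)2, THF/DMPU, −78 °C) would give the (1Z,3E)-iododiene F6.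
  - Iodine–lithium exchange (t-BuLi, Et2O, −78 °C) and trapping with i-PrOBpin would give the dienylboronate F7 with retention of both geometries.
  - Suzuki–Miyaura coupling of the boronate with enol phosphate 11 (PdCl2(PPh3)2, aq. Na2CO3, THF, 45 °C) comes back to the route at amidotriene 21.

3. Step 14.
- Risk: poor facial selectivity at C8a, or metal-induced migration of the enecarbamate double bond to C4a=C8a, which would erase C4a.
- Fallback: the order of desilylation and reduction is swapped, so that a directing group rather than steric shielding picks the face.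
  - Setting out from dienecarbamate 22, n-Bu4NF in THF would give the dienecarbamate alcohol F8. Its axial C3 hydroxyl lies on the face where H8a is needed.
  - Hydroxyl-directed homogeneous hydrogenation with [Ir(cod)(PCy3)(py)]PF6 (H2, CH2Cl2, rt) should deliver hydrogen from that face. It comes back to the route at alcohol 24 in the same number of steps.

Further compounds
F1 | step 13 | tert-butyl (2S,3R)-6-[(3E,9R)-9-tert-butoxydodec-3-en-1-yn-1-yl]-3-hydroxy-2-methyl-3,4-dihydropyridine-1(2H)-carboxylate | C[C@@H]1N(C(=O)OC(C)(C)C)C(C#C/C=C/CCCC[C@H](OC(C)(C)C)CCC)=CC[C@H]1O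
F2 | step 13 | tert-butyl (2S,3R)-6-[(3E,9R)-9-tert-butoxydodec-3-en-1-yn-1-yl]-2-methyl-3-(triisopropylsilyloxy)-3,4-dihydropyridine-1(2H)-carboxylate | C[C@@H]1N(C(=O)OC(C)(C)C)C(C#C/C=C/CCCC[C@H](OC(C)(C)C)CCC)=CC[C@H]1O[Si](C(C)C)(C(C)C)C(C)C
F3 | step 13 | tert-butyl (2S,3R)-6-[(1Z,3E,9R)-9-tert-butoxydodeca-1,3-dien-1-yl]-2-methyl-3-(triisopropylsilyloxy)-3,4-dihydropyridine-1(2H)-carboxylate | C[C@@H]1N(C(=O)OC(C)(C)C)C(/C=C\C=C\CCCC[C@H](OC(C)(C)C)CCC)=CC[C@H]1O[Si](C(C)C)(C(C)C)C(C)C
F4 | step 13 | tert-butyl (2S,3R,4aS,5S)-5-[(R)-5-tert-butoxyoctyl]-2-methyl-3-(triisopropylsilyloxy)-3,4,4a,5-tetrahydroquinoline-1(2H)-carboxylate | CC(C)[Si](C(C)C)(C(C)C)O[C@@H]1C[C@H]2[C@@H](CCCC[C@H](OC(C)(C)C)CCC)C=CC=C2N(C(=O)OC(C)(C)C)[C@H]1C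
F5 | step 13 | tert-butyl (2S,3R,4aS,5S,8aR)-5-[(R)-5-tert-butoxyoctyl]-2-methyl-3-(triisopropylsilyloxy)octahydroquinoline-1(2H)-carboxylate | CC(C)[Si](C(C)C)(C(C)C)O[C@@H]1C[C@H]2[C@@H](CCCC[C@H](OC(C)(C)C)CCC)CCC[C@H]2N(C(=O)OC(C)(C)C)[C@H]1C
F6 | step 12 | (1Z,3E,9R)-9-tert-butoxy-1-iodododeca-1,3-diene | CCC[C@@H](OC(C)(C)C)CCCC/C=C/C=C\I
F7 | step 12 | 2-[(1Z,3E,9R)-9-tert-butoxydodeca-1,3-dien-1-yl]-4,4,5,5-tetramethyl-1,3,2-dioxaborolane | CCC[C@@H](OC(C)(C)C)CCCC/C=C/C=C\B1OC(C)(C)C(C)(C)O1
F8 | step 14 | tert-butyl (2S,3R,4aS,5S)-5-[(R)-5-tert-butoxyoctyl]-3-hydroxy-2-methyl-3,4,4a,5-tetrahydroquinoline-1(2H)-carboxylate | O[C@@H]1C[C@H]2[C@@H](CCCC[C@H](OC(C)(C)C)CCC)C=CC=C2N(C(=O)OC(C)(C)C)[C@H]1C
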